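The constants used here are made up; the flask was simulated.

Take four flasks that differ in temperature, each holding a racemate that a single-handed catalyst works through, and ask what the temperature does to the excess.

| setting | north-east | north | south | east |
|---|---|---|---|---|
| left-handed substrate | 0.30 M | 0.30 M | 0.30 M | 0.30 M |
| partner | 1.10 equiv | 1.10 equiv | 1.10 equiv | 1.10 equiv |
| precatalyst | 10 mol% | 10 mol% | 10 mol% | 10 mol% |
| right-handed substrate | 0.30 M | 0.30 M | 0.30 M | 0.30 M |
| temperature | 0 °C | 50 °C | 25 °C | −25 °C |
| time | 3.0 min | 3.0 min | 3.0 min | 3.0 min |

    partner + free catalyst + left-handed substrate → free catalyst + left-handed product (k1 = 11.9 M⁻² min⁻¹, Ea1 = 46.0 kJ mol⁻¹)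
    2 free catalyst → spent catalyst (k2 = 31.4 M⁻¹ min⁻¹, Ea2 = 63.0 kJ mol⁻¹)
    precatalyst ⇌ free catalyst (K3 = 1.9, k3 = 1.53 min⁻¹, Ea3 = 91.0 kJ mol⁻¹, ΔH3 = −34.0 kJ mol⁻¹)
    partner + free catalyst + right-handed substrate → free catalyst + right-handed product (k4 = 5.20 M⁻² min⁻¹, Ea4 = 46.0 kJ mol⁻¹)
    partner → decomposed reagent (k5 = 0.0616 min⁻¹, Ea5 = 86.0 kJ mol⁻¹)
    (constants at 25 °C)

- free catalyst is single-handed; left-handed substrate and right-handed substrate are mirror images of each other, charged as a racemate, each of them at the stated concentration
- where a step has two of a species, its rate is k times that concentration squared, and two are used at each turn
- the list of constants is for 25 °C, to be carried to other temperatures by the activation energies and enthalpies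
- an excess is the difference of the two amounts in percent of their sum
- an excess is below zero if the other one leads

- the flask with the highest excess of left-handed product over right-handed product ("all alike" if they lie within 1.5 percentage points) (north-east / north / south / east / all alike)
- excess of left-handed product over right-handed product at the end, north-east
- excess of left-handed product over right-handed product at the end, north
- excess of left-handed product over right-handed product at the end, south
- excess of left-handed product over right-handed product at the end, east

I looked for one number into which the givens fold. Steps 1 and 4 both have partner and free catalyst on their left, so whatever c partner and c free catalyst do, the two substrates feel them together, and the left-handed substrate reacts faster than the right-handed one by a fixed ratio. I called this ratio s, the selectivity factor: the rate constant of step 1 over that of step 4, 2.29. Since the two activation energies are equal, s stayed the same at each temperature. At the start, then, the excess of left-handed product is s minus one over s plus one, 39.2 %.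

Was one number enough? Left-handed substrate is used up faster, so its product falls behind. Expanding the two first-order decays, I found that, while little is used, the excess shrinks by its own value times the used share over one plus s. Taking both as fractions, that is 0.119 of excess lost per unit of used share. So the crossing lay near 12.6 % of the left-handed substrate used, where the margin of 1.5 percentage points is spent. The number s says nothing about how much is used, and that amount follows c partner and c free catalyst over the whole time. My commitment was therefore 39.2 % for a flask that hardly reacts, and a conditional "all alike" for the others.

The forecast said all alike, with 39 % north-east, 38.1 % north, 38 % south and 39.2 % east, reasoning that the excess “falls only as the left-handed substrate depletes”.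

The simulation gave all alike: 39.1 % north-east, 38.2 % north, 38.0 % south, 39.2 % east.

South kept 91 % of its left-handed substrate, and at that cost s gives 38.1 %, against 38.0 % found. North ended with spent catalyst at 85.9 % and partner at 5.29 %, which s does not contain, yet it kept 92 % of its left-handed substrate and 38.2 %. The neighbour was east with 40 mol% of precatalyst. Neither s nor the cost contains the loading, so the same reckoning gave 39.2 % for the neighbour as long as it barely reacted, and the neighbour gave 39.2 %, with >99.9 % of its left-handed substrate still there.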